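## Analysis of the target

The target is a 2,3-dihydro-1-benzofuran (numbering O1, C2, C3, C3a, C4 to C7, C7a; ring A is the benzo ring, ring B the pendant aryl group). C2 carries ring B (4-hydroxy-3,5-dimethoxyphenyl), C3 a hydroxymethyl group, C5 an (E)-propenoic acid chain and C7 a methoxy group. The only stereocentres are the adjacent C2 (S) and C3 (R). Aryl and hydroxymethyl are trans, which is also the more stable arrangement, so the real task is absolute control at one centre and relay to the other. The free phenol of ring B sits para to C2, so the benzylic O1–C2 bond can open towards a quinone methide under base, acid or oxidants. The cinnamic acid alkene rules out hydrogenolysis at the end, and both rings are electron-rich. Any intermediate with positive charge or a leaving group at C2 can lose the C3 proton and fall back to an aromatic benzofuran, which is the main hazard of any ionic construction of the C2–aryl bond. The plan rests on the O1–C2=C3 unit of a 7-methoxybenzofuran: it is an enol ether held in ring A, nucleophilic at C3 and able to carry positive charge at C2 through O1. A carbene can therefore bridge C2 and C3, and the resulting cyclopropane, with O1 as donor and an ester as acceptor, is a strained electrophile at C2.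

## Retrosynthetic reasoning

**C5–alkene bond and the phenol mask.** The acrylic acid of 20 is cut first, between C5 of ring A and the alkene carbon, giving aryl bromide 17 and acrylic acid 18 (Heck reaction). Bromine at C5 is a good placeholder: it should be inert to a copper carbene, to a Lewis acid, to hydroxide and to alkyl radicals, and it is already present in the commercial aldehyde 1. The acetate on ring B of 17 is removed in the same pot via 19, so the fragile free para-hydroxybenzyl ether appears only in the last operation.

**The hydroxymethyl carbon.** The CH2OH carbon of 17 is traced back to the methylene of the acetic acid arm in 14; in the forward sense the bond from that methylene to the carboxyl carbon is replaced by a C–O bond (decarboxylative hydroxylation). This retron is accepted because it lets an ester, an acceptor, sit on the carbon attached to C3 in the earlier steps. The radical step dictates protection: a free 2,6-dimethoxyphenol is a chain-breaking hydrogen donor, so acid 12 is acetylated to 14 first. Acid 12 comes from ethyl ester 11 by saponification.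

**C2–aryl bond.** In 11 the carbon bearing O1 and the aryl group (C2) stands 1,3 to the ester α-carbon, which is the retron of a donor–acceptor cyclopropane. Cutting C2–aryl and joining C2 to the ester α-carbon gives cyclopropane 9 and 2,6-dimethoxyphenol 10. Cutting here, and not at O1–C2 or C3–C3a, keeps ring A and its oxygen intact and brings ring B in as an unfunctionalised phenol. The forward reaction has to deliver the arene to C2 anti to the C3 arm and faster than the C3 proton is lost.

**The cyclopropane.** The two bonds from the ester-bearing carbon of 9 to C2 and C3 are cut to benzofuran 7 and ethyl diazoacetate 8. This is where absolute configuration enters: a chiral catalyst selects the face of C2=C3 and so fixes C3. The bond to C3 stays in the target; the bond to C2 is temporary.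

**Benzofuran 7.** Decarboxylation leads back to acid 6 and ester 5. The furan ring of 5 is cut at C2–C3 (aldol condensation) and at O1–C2 (phenol alkylation), giving aldehyde 1 and ethyl bromoacetate 2. These are three routine steps, so the risk of the route sits in the carbene step and the opening that follows.

## Alternatives that were turned down

**Alternative 1:** Both the C2–aryl and the C3–carbon bond are cut at once, back to 5-(dimethoxymethyl)-7-methoxy-1-benzofuran A1, the ring B boronic ester 2-[4-(benzyloxy)-3,5-dimethoxyphenyl]-4,4,5,5-tetramethyl-1,3,2-dioxaborolane A2 and allyl acetate A3.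
- Forward key step: A1 is lithiated at C2 and added to A2 to give a boron ate complex. A chiral allyl–palladium electrophile (Pd2(dba)3, chiral bisphosphine) then attacks C3 while the aryl group shifts from boron to C2, dearomatising the furan ring without closing a ring. The product is boronate A4, with aryl trans to allyl.
- For it: it is the most convergent plan. Both skeletal bonds and both stereocentres arise in one catalytic step, and the aryl group arrives as a boron-bound nucleophile, so neither Friedel–Crafts regiochemistry nor proton loss to a benzofuran is an issue. On these points it is stronger than the chosen plan.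
- Against it: A4 carries a tertiary, benzylic, oxygen-substituted C2–B bond that must be replaced by hydrogen with retention at a centre prone to ionisation. The allyl arm must be cut back by two carbons (isomerisation, oxidative cleavage, reduction). The acetal must be unmasked and homologated, and the benzyl ether removed in the presence of the acrylic acid alkene. The 1,2-shift is also less assured on benzofuran ate complexes than on more nucleophilic heteroarenes.
- Comparison: the endgame is at least six steps against five, with two stereochemically delicate operations. The chosen plan offers instead a catalytic asymmetric step of a type known on benzofurans, no surplus boron, and a one-carbon excision in a single decarboxylative operation.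

**Alternative 2:** The O1–C2 bond is cut, back to the open-chain diarylpropanol methyl (E)-3-{4-hydroxy-3-[(2R)-1-hydroxy-3-(4-hydroxy-3,5-dimethoxyphenyl)propan-2-yl]-5-methoxyphenyl}prop-2-enoate A5.
- Forward key step: Ag2O oxidises the ring B phenol of A5 to its para-quinone methide, and the ring A phenol adds to the exocyclic carbon (5-exo closure of the dihydrofuran ring). The product is methyl ester A6, one saponification from the target.
- For it: every carbon of the target is in place, so nothing has to be excised; the closure is mild and trans-selective by substrate control; the endgame is one step. On carbon economy and length of the endgame it is stronger.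
- Against it: the stereochemical problem is only moved. The C3 stereocentre of A5 must be made beforehand, most plausibly by a stoichiometric auxiliary alkylation costing several steps. A5 holds two oxidisable phenols, and the ferulate-type phenol of ring A is itself prone to oxidative radical coupling with Ag2O. The quinone methide can also tautomerise to a styrene by loss of the C3 proton, erasing the only preset stereocentre.
- Comparison: the chosen plan sets C3 by catalysis in the ring-building step and drives the C2 bond by ring strain, with no phenol oxidation anywhere in the route.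

**Alternative 3:** The C3–C3a bond is cut by a retro ring contraction, back to the flavanone 4-[(2S)-6-bromo-8-methoxy-4-oxo-3,4-dihydro-2H-chromen-2-yl]-2,6-dimethoxyphenyl 2,2-dimethylpropanoate A7.
- Forward key step: PhI(OAc)2 (trivalent iodine) with catalytic H2SO4 in methanol and an orthoformate converts the enol ether of A7 into an α-iodanyl species. Ring carbon C4a then migrates from the carbonyl carbon to C3 as iodobenzene leaves, contracting the pyranone. The old carbonyl carbon becomes the methyl ester of trans dihydrobenzofuran A8.
- For it: the C2–aryl bond comes from ordinary chalcone and flavanone chemistry, not from a new arylation. The ester carbon of A8 is the hydroxymethyl carbon, so one hydride reduction replaces the excision needed in the chosen plan, and the endgame is shorter. On these points it is stronger.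
- Against it: everything depends on one enantiomer of A7. Such flavanones racemise by reversible ring opening to the 2'-hydroxychalcone under the acid present, the more so with an electron-rich ring B, and an enantioselective entry to so substituted a flavanone is itself uncertain. Ring B can compete as the migrating group (the isoflavone pathway), and simple dehydrogenation to the flavone is possible.
- Comparison: the chosen plan stores its absolute configuration in a cyclopropane that cannot racemise and creates it catalytically, at the price of one carbon that has to be removed later.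

Key step: step 4

Assumption (remark on the chemistry): the (R,R) antipode of the tert-butyl bis(oxazoline) ligand is taken to give the (1R,1aR,6bS) adduct 9; both antipodes are commercial, so the opposite sense of induction would be met by the mirror-image ligand with no other change.

## Route

Step 1
Reactants: 1 5-bromo-2-hydroxy-3-methoxybenzaldehyde; 2 ethyl bromoacetate
Product: 5 ethyl 5-bromo-7-methoxy-1-benzofuran-2-carboxylate, via aryloxyacetate aldehyde 3 (not isolated), via aldol adduct 4 (not isolated)
Conditions: K2CO3, DMF, rt then 95 °C
Reagents that add atoms: none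
Why: Williamson O-alkylation of the phenoxide gives 3; on heating, carbonate deprotonates the activated OCH2 group, and intramolecular aldol addition to the ortho aldehyde (4) followed by dehydration gives the aromatic benzofuran ester.

Step 2
Reactants: 5 ethyl 5-bromo-7-methoxy-1-benzofuran-2-carboxylate
Product: 6 5-bromo-7-methoxy-1-benzofuran-2-carboxylic acid
Conditions: NaOH, EtOH/H2O, reflux; then aq. HCl
Reagents that add atoms: sodium hydroxide, [Na+].[OH-]
Why: Ester saponification; the aryl bromide, the methyl ether and the benzofuran are inert to aqueous hydroxide.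

Step 3
Reactants: 6 5-bromo-7-methoxy-1-benzofuran-2-carboxylic acid
Product: 7 5-bromo-7-methoxy-1-benzofuran
Conditions: Cu powder, quinoline, 200 °C
Reagents that add atoms: none
Why: Copper-mediated protodecarboxylation of a heteroaryl 2-carboxylic acid; CO2 is lost from the position next to the ring oxygen through an aryl–copper species that is protonated in the medium.

Step 4
Reactants: 7 5-bromo-7-methoxy-1-benzofuran; 8 ethyl diazoacetate
Product: 9 ethyl (1R,1aR,6bS)-5-bromo-3-methoxy-1a,6b-dihydro-1H-cyclopropa[b][1]benzofuran-1-carboxylate (exo ester)
Conditions: (CuOTf)2·C6H6 (2 mol%), (R,R)-t-Bu-box [2,2'-(propane-2,2-diyl)bis((4R)-4-tert-butyl-4,5-dihydro-1,3-oxazole), 4.4 mol%], 8 added by syringe pump, CH2Cl2, 0 °C to rt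
Reagents that add atoms: none
Why: The monovalent-copper bis(oxazoline) complex decomposes 8 with loss of N2 to an electrophilic copper carbene, which is attacked by the most nucleophilic π-bond of 7, the O1–C2=C3 enol ether, bonding first at C3 while positive charge is carried at C2 beside O1, and collapse onto C2 then closes the three-membered ring. The closest known reaction type is the copper bis(oxazoline) asymmetric cyclopropanation of furans, benzofurans and other enol ethers with diazoacetates. The one new ring is closed by a concerted but asynchronous [2+1] carbene transfer, suprafacial across C2=C3, so the ring fusion at C1a and C6b can only be cis. C6b (the future C3) is set by the face of the alkene that the C2-symmetric ligand leaves open, its tert-butyl groups blocking two diagonal quadrants around the carbene, and C1a follows from the cis fusion. C1 is set by the exo preference, the ester turning away from the benzo ring and the ligand wall in the transition state. The step needs chemoselectivity for C2=C3 over the benzo ring and the C–Br bond, which the enol-ether polarisation and the inertness of aryl bromides to copper carbenes secure, and it needs addition to outrun carbene dimerisation, which slow addition of 8 secures. The 7-methoxy group keeps O1 electron-rich and lies away from the reacting face.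

Step 5
Reactants: 9 ethyl (1R,1aR,6bS)-5-bromo-3-methoxy-1a,6b-dihydro-1H-cyclopropa[b][1]benzofuran-1-carboxylate; 10 2,6-dimethoxyphenol
Product: 11 ethyl 2-[(2S,3S)-5-bromo-2-(4-hydroxy-3,5-dimethoxyphenyl)-7-methoxy-2,3-dihydro-1-benzofuran-3-yl]acetate (2,3-trans)
Conditions: Sc(OTf)3 (10 mol%), 10 (3 equiv), 4 Å MS, CH2Cl2, −20 °C to rt
Reagents that add atoms: none
Why: Proposed new method: Sc(OTf)3 binds the ester carbonyl of 9, and the strained C1a–C1 bond, pushed by the lone pair of the ring oxygen directly on C1a (which is why this bond and not C6b–C1 breaks) and pulled by the scandium-bound ester, heterolyses towards an oxocarbenium–enolate pair. The para carbon of 10 (para to the coplanar hydrogen-bonded OH, flanked only by hydrogens, both ortho positions blocked) attacks C1a, the future C2, on the face opposite the departing carbon, so the aryl group ends trans to the acetate arm while C3 is untouched, and proton transfer from the arenium ion to the enolate releases 11 and the catalyst. The closest known reaction types are the Sc(OTf)3-catalysed Friedel–Crafts opening of donor–acceptor cyclopropane diesters by electron-rich arenes and the acid-promoted alcoholysis of 2-alkoxycyclopropane carboxylates.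

Step 6
Reactants: 11 ethyl 2-[(2S,3S)-5-bromo-2-(4-hydroxy-3,5-dimethoxyphenyl)-7-methoxy-2,3-dihydro-1-benzofuran-3-yl]acetate
Product: 12 2-[(2S,3S)-5-bromo-2-(4-hydroxy-3,5-dimethoxyphenyl)-7-methoxy-2,3-dihydro-1-benzofuran-3-yl]acetic acid
Conditions: LiOH·H2O, THF/H2O, 0 °C to rt; then 1 M HCl
Reagents that add atoms: lithium hydroxide, [Li+].[OH-]
Why: Ester saponification at room temperature; neither stereocentre is acidic (C3 is β to the carboxylate), and the phenoxide-driven opening of O1–C2 is slow under these conditions and would in any case re-close to the more stable trans isomer.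

Step 7
Reactants: 12 2-[(2S,3S)-5-bromo-2-(4-hydroxy-3,5-dimethoxyphenyl)-7-methoxy-2,3-dihydro-1-benzofuran-3-yl]acetic acid
Product: 14 2-[(2S,3S)-2-[4-(acetyloxy)-3,5-dimethoxyphenyl]-5-bromo-7-methoxy-2,3-dihydro-1-benzofuran-3-yl]acetic acid, via mixed acetic anhydride 13 (not isolated)
Conditions: Ac2O, pyridine, rt; then H2O, THF
Reagents that add atoms: acetic anhydride, CC(=O)OC(C)=O; water, O
Why: Nucleophilic acyl substitution: the phenol is acetylated and the carboxylic acid is carried as the mixed anhydride 13, which water hydrolyses on work-up while the aryl acetate stays. The acetate removes the chain-breaking phenolic O–H before the radical step and damps quinone-methide opening of O1–C2 in the later heated step.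

Step 8
Reactants: 14 2-[(2S,3S)-2-[4-(acetyloxy)-3,5-dimethoxyphenyl]-5-bromo-7-methoxy-2,3-dihydro-1-benzofuran-3-yl]acetic acid
Product: 17 4-[(2S,3R)-5-bromo-3-(hydroxymethyl)-7-methoxy-2,3-dihydro-1-benzofuran-2-yl]-2,6-dimethoxyphenyl acetate, via Barton ester 15 (not isolated), via hydroperoxide 16 (not isolated)
Conditions: N-hydroxypyridine-2-thione, DCC, DMAP (cat.), CH2Cl2, 0 °C, dark; then t-BuSH, O2, PhMe, hν (W lamp), 0 °C; then P(OMe)3, rt
Reagents that add atoms: dioxygen, O=O
Why: Barton decarboxylative hydroxylation: under visible light the thiohydroxamate ester 15 fragments in a radical chain to CO2 and the primary radical on the C3 methylene, which O2 captures faster than the radical can abstract hydrogen or fragment; t-BuSH reduces the peroxyl radical to 16 and carries the chain, and P(OMe)3 reduces 16 to the alcohol. The radical centre is exocyclic, so C2 and C3 keep their configuration (the C3 descriptor changes to R only through priority).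

Step 9
Reactants: 17 4-[(2S,3R)-5-bromo-3-(hydroxymethyl)-7-methoxy-2,3-dihydro-1-benzofuran-2-yl]-2,6-dimethoxyphenyl acetate; 18 acrylic acid
Product: 20 (E)-3-[(2S,3R)-2-(4-hydroxy-3,5-dimethoxyphenyl)-3-(hydroxymethyl)-7-methoxy-2,3-dihydro-1-benzofuran-5-yl]prop-2-enoic acid (target), via acetoxy cinnamic acid 19 (not isolated)
Conditions: Pd(OAc)2 (5 mol%), P(o-tol)3 (12 mol%), Et3N, DMF, 100 °C; then LiOH, THF/H2O, rt; then 1 M HCl
Reagents that add atoms: none
Why: Heck reaction: zerovalent palladium inserts into the unhindered C5–Br bond, syn insertion of the acrylate and syn β-hydride elimination give the E-alkene 19, and hydroxide then cleaves the only ester present, the aryl acetate, before acidification releases 20. Both stereocentres are spectators, and cleaving the acetate on purpose in the same pot brings any partly deacetylated material to the one product.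

## Compound list

1 | 5-bromo-2-hydroxy-3-methoxybenzaldehyde | COc1cc(Br)cc(C=O)c1O | starting material
2 | ethyl bromoacetate | CCOC(=O)CBr | starting material
3 | ethyl 2-(4-bromo-2-formyl-6-methoxyphenoxy)acetate (not isolated) | CCOC(=O)COc1c(C=O)cc(Br)cc1OC | intermediate
4 | ethyl 5-bromo-3-hydroxy-7-methoxy-2,3-dihydro-1-benzofuran-2-carboxylate (aldol adduct, racemic diastereomer mixture, not isolated) | CCOC(=O)C1Oc2c(OC)cc(Br)cc2C1O | intermediate
5 | ethyl 5-bromo-7-methoxy-1-benzofuran-2-carboxylate | CCOC(=O)c1cc2cc(Br)cc(OC)c2o1 | intermediate
6 | 5-bromo-7-methoxy-1-benzofuran-2-carboxylic acid | OC(=O)c1cc2cc(Br)cc(OC)c2o1 | intermediate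
7 | 5-bromo-7-methoxy-1-benzofuran | COc1cc(Br)cc2ccoc12 | intermediate
8 | ethyl diazoacetate | CCOC(=O)C=[N+]=[N-] | starting material
9 | ethyl (1R,1aR,6bS)-5-bromo-3-methoxy-1a,6b-dihydro-1H-cyclopropa[b][1]benzofuran-1-carboxylate (exo ester) | CCOC(=O)[C@H]1[C@@H]2Oc3c(OC)cc(Br)cc3[C@H]12 | intermediate
10 | 2,6-dimethoxyphenol | COc1cccc(OC)c1O | starting material
11 | ethyl 2-[(2S,3S)-5-bromo-2-(4-hydroxy-3,5-dimethoxyphenyl)-7-methoxy-2,3-dihydro-1-benzofuran-3-yl]acetate | COc1cc([C@H]2Oc3c(OC)cc(Br)cc3[C@@H]2CC(=O)OCC)cc(OC)c1O | intermediate
12 | 2-[(2S,3S)-5-bromo-2-(4-hydroxy-3,5-dimethoxyphenyl)-7-methoxy-2,3-dihydro-1-benzofuran-3-yl]acetic acid | COc1cc([C@H]2Oc3c(OC)cc(Br)cc3[C@@H]2CC(=O)O)cc(OC)c1O | intermediate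
13 | acetic 2-[(2S,3S)-2-[4-(acetyloxy)-3,5-dimethoxyphenyl]-5-bromo-7-methoxy-2,3-dihydro-1-benzofuran-3-yl]acetic anhydride (not isolated) | COc1cc([C@H]2Oc3c(OC)cc(Br)cc3[C@@H]2CC(=O)OC(C)=O)cc(OC)c1OC(C)=O | intermediate
14 | 2-[(2S,3S)-2-[4-(acetyloxy)-3,5-dimethoxyphenyl]-5-bromo-7-methoxy-2,3-dihydro-1-benzofuran-3-yl]acetic acid | COc1cc([C@H]2Oc3c(OC)cc(Br)cc3[C@@H]2CC(=O)O)cc(OC)c1OC(C)=O | intermediate
15 | 2-sulfanylidenepyridin-1(2H)-yl 2-[(2S,3S)-2-[4-(acetyloxy)-3,5-dimethoxyphenyl]-5-bromo-7-methoxy-2,3-dihydro-1-benzofuran-3-yl]acetate (Barton ester, not isolated) | COc1cc([C@H]2Oc3c(OC)cc(Br)cc3[C@@H]2CC(=O)On4ccccc4=S)cc(OC)c1OC(C)=O | intermediate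
16 | 4-[(2S,3R)-5-bromo-3-(hydroperoxymethyl)-7-methoxy-2,3-dihydro-1-benzofuran-2-yl]-2,6-dimethoxyphenyl acetate (not isolated) | COc1cc([C@H]2Oc3c(OC)cc(Br)cc3[C@@H]2COO)cc(OC)c1OC(C)=O | intermediate
17 | 4-[(2S,3R)-5-bromo-3-(hydroxymethyl)-7-methoxy-2,3-dihydro-1-benzofuran-2-yl]-2,6-dimethoxyphenyl acetate | COc1cc([C@H]2Oc3c(OC)cc(Br)cc3[C@@H]2CO)cc(OC)c1OC(C)=O | intermediate
18 | acrylic acid | C=CC(=O)O | starting material
19 | (E)-3-[(2S,3R)-2-[4-(acetyloxy)-3,5-dimethoxyphenyl]-3-(hydroxymethyl)-7-methoxy-2,3-dihydro-1-benzofuran-5-yl]prop-2-enoic acid (not isolated) | COc1cc([C@H]2Oc3c(OC)cc(/C=C/C(=O)O)cc3[C@@H]2CO)cc(OC)c1OC(C)=O | intermediate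
20 | (E)-3-[(2S,3R)-2-(4-hydroxy-3,5-dimethoxyphenyl)-3-(hydroxymethyl)-7-methoxy-2,3-dihydro-1-benzofuran-5-yl]prop-2-enoic acid | COc1cc([C@H]2Oc3c(OC)cc(/C=C/C(=O)O)cc3[C@@H]2CO)cc(OC)c1O | target

## Step count and least certain steps

Total step count: 9. Longest linear sequence: 9 steps (1 to 20).

**Step 5 (Proposed new method).** The most likely failure is loss of the C3 proton from the oxocarbenium ion, which re-aromatises the furan ring before the neutral and only moderately nucleophilic arene has bonded to C2. Lesser risks are attack through the phenol oxygen, attack at the arene position ortho and para to the methoxy groups, and renewed ionisation of the benzylic O1–C2 bond of the product followed by a second arylation.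

Fallback (sets out from 9, returns at 11), which replaces the neutral arene by an aryl–metal nucleophile and uses known reaction types throughout:
- 9 is opened in methanol with catalytic p-TsOH at 0 °C, where the solvent captures C2 far faster than a proton is lost, to give the methyl acetal ethyl 2-[(2S,3S)-5-bromo-2,7-dimethoxy-2,3-dihydro-1-benzofuran-3-yl]acetate F1.
- Exchange with PhSO2H and CaCl2 in CH2Cl2 gives the anomeric sulfone ethyl 2-[(2R,3S)-2-(benzenesulfonyl)-5-bromo-7-methoxy-2,3-dihydro-1-benzofuran-3-yl]acetate F2.
- Commercial 4-bromo-2,6-dimethoxyphenol is silylated (TBSCl, imidazole, DMF) to (4-bromo-2,6-dimethoxyphenoxy)(tert-butyl)dimethylsilane F3, converted with Mg in THF into {4-[tert-butyl(dimethyl)silyl]oxy-3,5-dimethoxyphenyl}magnesium bromide F4 and transmetalated with ZnBr2.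
- The arylzinc reagent displaces the sulfinate of F2 (THF, rt) within a zinc-paired ion pair, the aryl group entering anti to the C3 arm, to give ethyl 2-[(2S,3S)-5-bromo-2-{4-[tert-butyl(dimethyl)silyl]oxy-3,5-dimethoxyphenyl}-7-methoxy-2,3-dihydro-1-benzofuran-3-yl]acetate F5. The ester and the aryl bromide tolerate the zinc reagent.
- TBAF in THF at 0 °C returns 11.

**Step 4 (key step).** The most likely failures are insufficient facial discrimination on a benzo-fused enol ether and carbene dimerisation outrunning addition to a C2=C3 bond that is part of an aromatic furan.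

Fallback (sets out from 7, returns at 9): dirhodium tetraacetate Rh2(OAc)4 (1 mol%) with slow addition of 8 in CH2Cl2, the more electrophilic rhodium carbene coping better with the aromatic enol ether, gives the racemate rac-ethyl exo-5-bromo-3-methoxy-1a,6b-dihydro-1H-cyclopropa[b][1]benzofuran-1-carboxylate F6. Preparative chromatography on a chiral stationary phase then delivers the (1R,1aR,6bS) enantiomer, which is 9. Absolute configuration then comes from a separation and not from the catalyst.

**Step 8.** The likely failures are hydrogen-atom transfer from the thiol to the primary radical before oxygen capture (simple reduction), attack of peroxyl radicals on the electron-rich rings or the doubly activated C2–H, and β-scission of the radical with opening of the dihydrofuran ring towards a stabilised C2 radical.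

Fallback (sets out from 14, returns at 17): 14 is converted into 15 as before, and 15 is photolysed in CH2Cl2 with TEMPO (3 equiv) in the absence of thiol and oxygen. The radical combines with the persistent nitroxide at a near diffusion-controlled rate, giving the alkoxyamine 4-[(2S,3R)-5-bromo-7-methoxy-3-{[(2,2,6,6-tetramethylpiperidin-1-yl)oxy]methyl}-2,3-dihydro-1-benzofuran-2-yl]-2,6-dimethoxyphenyl acetate F7. Zn dust in AcOH/THF/H2O at 50 °C then cleaves the N–O bond to 17.

**Step 9.** The likely failures are slow oxidative addition into the electron-rich C5–Br bond with decay of the catalyst, and, at 100 °C under amine base, premature loss of the acetate followed by phenoxide-driven opening of O1–C2 (epimerisation at C2 or loss of formaldehyde).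

Fallback (sets out from 17, returns at 20): Suzuki–Miyaura coupling of 17 with commercial ethyl (E)-3-(4,4,5,5-tetramethyl-1,3,2-dioxaborolan-2-yl)prop-2-enoate (PdCl2(dppf), K3PO4, dioxane/H2O, 70 °C) replaces alkene insertion by transmetalation at lower temperature. It gives ethyl (E)-3-[(2S,3R)-2-[4-(acetyloxy)-3,5-dimethoxyphenyl]-3-(hydroxymethyl)-7-methoxy-2,3-dihydro-1-benzofuran-5-yl]prop-2-enoate F8, whose aryl acetate may already be partly cleaved. LiOH in THF/H2O at rt, then 1 M HCl, removes the ethyl ester and the acetate together to give 20.

**Step 3.** At 200 °C over copper the C5–Br bond may suffer reductive debromination or Ullmann-type coupling.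

Fallback (sets out from 1 and 2, returns at 7): the alkylation is run at room temperature (K2CO3, DMF) and 3 is isolated. LiOH in THF/H2O gives 2-(4-bromo-2-formyl-6-methoxyphenoxy)acetic acid F9. NaOAc in Ac2O/AcOH at reflux then closes the furan ring by an intramolecular Perkin-type condensation and expels CO2 in the same operation, giving 7 without copper and at a lower temperature.

## Further compounds

F1 | step 5 | ethyl 2-[(2S,3S)-5-bromo-2,7-dimethoxy-2,3-dihydro-1-benzofuran-3-yl]acetate | CO[C@H]1Oc2c(OC)cc(Br)cc2[C@@H]1CC(=O)OCC
F2 | step 5 | ethyl 2-[(2R,3S)-2-(benzenesulfonyl)-5-bromo-7-methoxy-2,3-dihydro-1-benzofuran-3-yl]acetate | O=S(=O)(c1ccccc1)[C@H]2Oc3c(OC)cc(Br)cc3[C@@H]2CC(=O)OCC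
F3 | step 5 | (4-bromo-2,6-dimethoxyphenoxy)(tert-butyl)dimethylsilane | COc1cc(Br)cc(OC)c1O[Si](C)(C)C(C)(C)C
F4 | step 5 | {4-[tert-butyl(dimethyl)silyl]oxy-3,5-dimethoxyphenyl}magnesium bromide | COc1cc([Mg]Br)cc(OC)c1O[Si](C)(C)C(C)(C)C
F5 | step 5 | ethyl 2-[(2S,3S)-5-bromo-2-{4-[tert-butyl(dimethyl)silyl]oxy-3,5-dimethoxyphenyl}-7-methoxy-2,3-dihydro-1-benzofuran-3-yl]acetate | COc1cc([C@H]2Oc3c(OC)cc(Br)cc3[C@@H]2CC(=O)OCC)cc(OC)c1O[Si](C)(C)C(C)(C)C
F6 | step 4 | rac-ethyl exo-5-bromo-3-methoxy-1a,6b-dihydro-1H-cyclopropa[b][1]benzofuran-1-carboxylate | CCOC(=O)[C@H]1[C@@H]2Oc3c(OC)cc(Br)cc3[C@H]12.CCOC(=O)[C@@H]1[C@H]2Oc3c(OC)cc(Br)cc3[C@@H]12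
F7 | step 8 | 4-[(2S,3R)-5-bromo-7-methoxy-3-{[(2,2,6,6-tetramethylpiperidin-1-yl)oxy]methyl}-2,3-dihydro-1-benzofuran-2-yl]-2,6-dimethoxyphenyl acetate | COc1cc([C@H]2Oc3c(OC)cc(Br)cc3[C@@H]2CON4C(C)(C)CCCC4(C)C)cc(OC)c1OC(C)=O
F8 | step 9 | ethyl (E)-3-[(2S,3R)-2-[4-(acetyloxy)-3,5-dimethoxyphenyl]-3-(hydroxymethyl)-7-methoxy-2,3-dihydro-1-benzofuran-5-yl]prop-2-enoate | COc1cc([C@H]2Oc3c(OC)cc(/C=C/C(=O)OCC)cc3[C@@H]2CO)cc(OC)c1OC(C)=O
F9 | step 3 | 2-(4-bromo-2-formyl-6-methoxyphenoxy)acetic acid | COc1cc(Br)cc(C=O)c1OCC(=O)O
A1 | alternative 1 | 5-(dimethoxymethyl)-7-methoxy-1-benzofuran | COc1cc(C(OC)OC)cc2ccoc12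
A2 | alternative 1 | 2-[4-(benzyloxy)-3,5-dimethoxyphenyl]-4,4,5,5-tetramethyl-1,3,2-dioxaborolane | COc1cc(B2OC(C)(C)C(C)(C)O2)cc(OC)c1OCc1ccccc1
A3 | alternative 1 | allyl acetate | C=CCOC(C)=O
A4 | alternative 1 | 2-[(2S,3S)-3-allyl-2-[4-(benzyloxy)-3,5-dimethoxyphenyl]-5-(dimethoxymethyl)-7-methoxy-2,3-dihydro-1-benzofuran-2-yl]-4,4,5,5-tetramethyl-1,3,2-dioxaborolane (aryl trans to allyl) | COc1cc([C@@]2(B4OC(C)(C)C(C)(C)O4)Oc3c(OC)cc(C(OC)OC)cc3[C@@H]2CC=C)cc(OC)c1OCc1ccccc1
A5 | alternative 2 | methyl (E)-3-{4-hydroxy-3-[(2R)-1-hydroxy-3-(4-hydroxy-3,5-dimethoxyphenyl)propan-2-yl]-5-methoxyphenyl}prop-2-enoate | COC(=O)/C=C/c1cc(OC)c(O)c(c1)[C@@H](Cc1cc(OC)c(O)c(OC)c1)CO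
A6 | alternative 2 | methyl (E)-3-[(2S,3R)-2-(4-hydroxy-3,5-dimethoxyphenyl)-3-(hydroxymethyl)-7-methoxy-2,3-dihydro-1-benzofuran-5-yl]prop-2-enoate | COc1cc([C@H]2Oc3c(OC)cc(/C=C/C(=O)OC)cc3[C@@H]2CO)cc(OC)c1O
A7 | alternative 3 | 4-[(2S)-6-bromo-8-methoxy-4-oxo-3,4-dihydro-2H-chromen-2-yl]-2,6-dimethoxyphenyl 2,2-dimethylpropanoate | COc1cc([C@@H]2CC(=O)c3cc(Br)cc(OC)c3O2)cc(OC)c1OC(=O)C(C)(C)C
A8 | alternative 3 | methyl (2S,3S)-5-bromo-2-[3,5-dimethoxy-4-(pivaloyloxy)phenyl]-7-methoxy-2,3-dihydro-1-benzofuran-3-carboxylate | COc1cc([C@H]2Oc3c(OC)cc(Br)cc3[C@@H]2C(=O)OC)cc(OC)c1OC(=O)C(C)(C)C
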